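**Assumptions (one line each)**
- 4-Bromocatechol, 4-hydroxycyclohexanone (made industrially from hydroquinone) and 4-(tert-butyldimethylsilyloxy)styrene are taken as commercially available.
- The target is (3S) by CIP analysis of the given SMILES. The Baeyer–Villiger enzyme is chosen, or an enantiocomplementary variant is used, so that it delivers lactone **4** as the (S)-enantiomer.

**Retrosynthesis**
1. The target comes from global aryl-silyl removal of the tris-TBS acetate **11**. The (E)-styrene C6=C7 comes from cross-metathesis of terminal alkene **9** with 4-silyloxystyrene.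
2. Alkene **9** comes from the C3 alcohol **8**, which comes from Wittig methylenation of lactol **7**. Lactol **7** comes from lactone **6**, whose arylethyl arm is made by Negishi coupling of the iodide **5** with a bis-silyloxy aryl bromide.
3. Iodide **5** comes from (S)-5-(2-hydroxyethyl)-γ-butyrolactone **4**. Lactone **4** comes from one desymmetrizing enzymatic Baeyer–Villiger oxidation of the mirror-symmetric 4-hydroxycyclohexanone (**3**).
4. That one oxidation sets C3 and converts the two identical ring arms into a CH₂CH₂OH arm and a CH₂CH₂C(=O) arm. The only ring formed is the γ-lactone, by spontaneous translactonization. Both arenes are already present in the starting materials.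

---

**Step 1**
Reactants: **1** 4-bromocatechol (Oc1ccc(Br)cc1O)
Product: **2** 4-bromo-1,2-bis(tert-butyldimethylsilyloxy)benzene
Conditions: TBSCl (2.5 equiv), imidazole, DMF, 0 °C → rt
Reagents that add atoms: TBSCl, CC(C)(C)[Si](C)(C)Cl
Why: Both phenols are silylated so that the aryl bromide survives organozinc, DIBAL and ylide steps. Aryl silyl ethers can later be removed under near-neutral conditions that leave the alkyl acetate intact (silyl ether protection).

**Step 2**
Reactants: **3** 4-hydroxycyclohexanone (OC1CCC(=O)CC1)
Product: **4** (S)-5-(2-hydroxyethyl)dihydrofuran-2(3H)-one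
Conditions: cyclohexanone monooxygenase (E. coli whole cells), glucose/glucose dehydrogenase for NADPH recycling, air, phosphate buffer pH 7.5, 30 °C; then acidify to pH 3 and extract
Reagents that add atoms: O₂ (O=O)
Why: Baeyer–Villiger oxidation. The enzyme inserts oxygen into only one of the two enantiotopic C–C bonds of the Cs-symmetric ketone, which sets the C–O stereocenter (future C3) and differentiates the two arms. The initial 5-hydroxyoxepan-2-one translactonizes to the γ-lactone by attack of the secondary OH, releasing the primary OH.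
Proposed new method: the closest known reaction is the cyclohexanone monooxygenase desymmetrization of 4-methyl and other 4-substituted cyclohexanones. The 4-OH substrate is assumed to be accepted, and the 7→5 acyl transfer is an intramolecular γ-lactone-forming transesterification.

**Step 3**
Reactants: **4**
Product: **5** (S)-5-(2-iodoethyl)dihydrofuran-2(3H)-one (ICC[C@@H]1CCC(=O)O1)
Conditions: PPh₃, I₂, imidazole, CH₂Cl₂, 0 °C → rt
Reagents that add atoms: I₂, II
Why: Appel iodination (SN2) at the primary carbon. The stereocenter is not touched, and the lactone masks the secondary oxygen.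

**Step 4**
Reactants: **5** and **2**
Product: **6** (R)-5-[2-(3,4-bis(TBSO)phenyl)ethyl]dihydrofuran-2(3H)-one
Conditions: Zn dust, LiCl, I₂ (cat.), THF, 40 °C to give the alkylzinc iodide; then **2**, Pd(OAc)₂/SPhos, THF, 50 °C
Reagents that add atoms: none
Why: Negishi coupling of a primary alkylzinc iodide, which tolerates the lactone, with an aryl bromide. This forms the C1–aryl bond; the descriptor changes from S to R only because CIP priorities change, and the stereocenter is unchanged.

**Step 5**
Reactants: **6**
Product: **7** lactol, 5-[2-(3,4-bis(TBSO)phenyl)ethyl]tetrahydrofuran-2-ol (anomeric mixture)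
Conditions: DIBAL-H (1.2 equiv), CH₂Cl₂, –78 °C; MeOH, then Rochelle salt
Reagents that add atoms: none
Why: Partial reduction of the lactone to the lactol, which is a masked C6 aldehyde with the C3 oxygen still tied up, so there is no racemization.

**Step 6**
Reactants: **7**
Product: **8** (S)-1-[3,4-bis(TBSO)phenyl]hept-6-en-3-ol
Conditions: Ph₃PCH₃Br (3 equiv), KHMDS (2.9 equiv), THF, 0 °C → rt
Reagents that add atoms: methyltriphenylphosphonium bromide, C[P+](c1ccccc1)(c1ccccc1)c1ccccc1.[Br-]
Why: Wittig methylenation of the lactol through its open hydroxy-aldehyde form installs C7 and releases the free C3–OH. The γ-hydroxy aldehyde cannot eliminate or epimerize, and C3 is untouched.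

**Step 7**
Reactants: **8**
Product: **9** (S)-1-[3,4-bis(TBSO)phenyl]hept-6-en-3-yl acetate
Conditions: Ac₂O, Et₃N, DMAP (cat.), CH₂Cl₂, 0 °C → rt
Reagents that add atoms: acetic anhydride, CC(=O)OC(C)=O
Why: Acylation of the secondary alcohol with retention of configuration. The aryl TBS ethers are stable to these conditions.

**Step 8**
Reactants: **9** and **10** 4-(tert-butyldimethylsilyloxy)styrene (C=Cc1ccc(O[Si](C)(C)C(C)(C)C)cc1)
Product: **11** (3S,6E)-1-[3,4-bis(TBSO)phenyl]-7-(4-TBSO-phenyl)hept-6-en-3-yl acetate
Conditions: Hoveyda–Grubbs II (5 mol %), 10 (4 equiv), CH₂Cl₂, 40 °C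
Reagents that add atoms: none
Why: Olefin cross-metathesis of a terminal alkene with an excess styrene gives the thermodynamically favored E-styrene and releases ethylene. The acetate and silyl ethers are inert to the Ru carbene.

**Step 9**
Reactants: **11**
Product: **12** target, (3S,6E)-1-(3,4-dihydroxyphenyl)-7-(4-hydroxyphenyl)hept-6-en-3-yl acetate
Conditions: LiOAc·2H₂O, DMF/H₂O (50:1), rt, under N₂; dilute AcOH work-up
Reagents that add atoms: none
Why: Acetate-catalyzed cleavage of aryl silyl ethers is selective over an alkyl acetate and over the alkene, and C3 is untouched.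

---

**Compound list**
1 | 4-bromocatechol | Oc1ccc(Br)cc1O | starting material
2 | 4-bromo-1,2-bis(TBSO)benzene | CC(C)(C)[Si](C)(C)Oc1ccc(Br)cc1O[Si](C)(C)C(C)(C)C | intermediate
3 | 4-hydroxycyclohexanone | OC1CCC(=O)CC1 | starting material
4 | (S)-5-(2-hydroxyethyl)dihydrofuran-2(3H)-one | OCC[C@@H]1CCC(=O)O1 | intermediate
5 | (S)-5-(2-iodoethyl)dihydrofuran-2(3H)-one | ICC[C@@H]1CCC(=O)O1 | intermediate
6 | (R)-5-[2-(3,4-bis(TBSO)phenyl)ethyl]dihydrofuran-2(3H)-one | CC(C)(C)[Si](C)(C)Oc1ccc(CC[C@@H]2CCC(=O)O2)cc1O[Si](C)(C)C(C)(C)C | intermediate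
7 | 5-[2-(3,4-bis(TBSO)phenyl)ethyl]tetrahydrofuran-2-ol (lactol, anomeric mixture) | CC(C)(C)[Si](C)(C)Oc1ccc(CC[C@@H]2CCC(O)O2)cc1O[Si](C)(C)C(C)(C)C | intermediate
8 | (S)-1-[3,4-bis(TBSO)phenyl]hept-6-en-3-ol | C=CCC[C@H](O)CCc1ccc(O[Si](C)(C)C(C)(C)C)c(O[Si](C)(C)C(C)(C)C)c1 | intermediate
9 | (S)-1-[3,4-bis(TBSO)phenyl]hept-6-en-3-yl acetate | C=CCC[C@H](OC(C)=O)CCc1ccc(O[Si](C)(C)C(C)(C)C)c(O[Si](C)(C)C(C)(C)C)c1 | intermediate
10 | 4-(TBSO)styrene | C=Cc1ccc(O[Si](C)(C)C(C)(C)C)cc1 | starting material
11 | (3S,6E)-tris-TBS-protected acetate | CC(=O)O[C@@H](CC/C=C/c1ccc(O[Si](C)(C)C(C)(C)C)cc1)CCc1ccc(O[Si](C)(C)C(C)(C)C)c(O[Si](C)(C)C(C)(C)C)c1 | intermediate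
12 | (3S,6E)-1-(3,4-dihydroxyphenyl)-7-(4-hydroxyphenyl)hept-6-en-3-yl acetate | CC(=O)O[C@@H](CC/C=C/c1ccc(O)cc1)CCc1ccc(O)c(O)c1 | target

**Totals:** 9 steps in total; longest linear sequence is 8 steps (Steps 2 to 9).

**Three steps most likely to fail, with fallbacks**
1. **Step 2 (enzymatic Baeyer–Villiger).** The 4-OH substrate may be poorly accepted, or the ee or the enantiomer may be wrong. Fallback: make (S)-lactone 4 from L-glutamic acid. Diazotize to (S)-5-oxotetrahydrofuran-2-carboxylic acid, apply Arndt–Eistert homologation, then reduce the acid selectively with BH₃·SMe₂.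
2. **Step 8 (cross-metathesis).** Conversion or E-selectivity may be poor with the polysilylated substrate. Fallback: take lactol 7 directly through Julia–Kocienski olefination with the 4-(TBSO)benzyl PT-sulfone, which installs the E-styrene in one step in place of Steps 6 and 8, followed by Steps 7 and 9 unchanged.
3. **Step 9 (final deprotection).** The free catechol may oxidize, or acetate may be lost. Fallback: change the phenol protection to MOM ethers, using MOM-protected aryl bromide 2 and MOM-protected styrene 10, and remove them at the end with mild acid such as PPTS in t-BuOH.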